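Friday's flask is slow: after 2.50 h its left-handed product reads 5.0%, and you want its state at 30 h.

| flask | left-handed substrate | right-handed substrate | coupling partner | free catalyst | remark | time |
|---|---|---|---|---|---|---|
| Friday's | 0.11 M | 0.11 M | 1.1 equiv | 5 mol% | the very flask that is asked about, followed so far |  |
| Wednesday's | 0.055 M | 0.055 M | 1.1 equiv | 5 mol% | run made earlier |  |
| flask | 0.11 M | 0.11 M | 1.10 equiv | 5 mol% |  | 30 h |

| run | time / h | left-handed substrate / % | right-handed substrate / % | left-handed product / % |
|---|---|---|---|---|
| Friday's | 0.200 | 49.5 | 49.7 | 0.7 |
| Friday's | 0.333 | 48.6 | 48.9 | 0.9 |
| Friday's | 0.667 | 48.4 | 49.6 | 1.2 |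
| Friday's | 1.33 | 48.2 | 48.9 | 2.6 |
| Friday's | 2.50 | 45.1 | 48.5 | 5.0 |
| Wednesday's | 2.50 | 49.5 | 48.6 | 1.1 |
| Wednesday's | 5.00 | 48.2 | 49.3 | 1.8 |
| Wednesday's | 8.00 | 46.7 | 48.6 | 3.9 |
| Wednesday's | 15.0 | 45.5 | 47.9 | 4.9 |
| Wednesday's | 30.0 | 43.2 | 45.7 | 6.8 |

(scatter of a reading: 0.5 percentage points)

- part of the left-handed substrate and right-handed substrate charged together that has reacted at 30 h
- excess of left-handed product over right-handed product in the product at 30 h
- excess of right-handed substrate over left-handed substrate among what is left of the two at 30 h

- free catalyst is single-handed; left-handed substrate and right-handed substrate are mirror images of each other, charged as a racemate, each of them at the stated concentration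
- an excess is below zero if the other one leads

Draw the curve first. At twice the concentration, Friday's opening product slope is this many times Wednesday's:

4.10

That ratio is read from the opening, and I do not use it to rescale the later clock. Wednesday's knee comes near 8.00 h, and after it the slope reads this fraction of the opening one:

0.270

As a rough reckoning, I take that fraction of Friday's opening slope as the left-handed substrate's steady loss from Friday's last reading to 30 h, so I expect it to reach 30.2%.

For the rest, reckon with what is left. If both substrates pass through the same catalyst and partner, each first order in itself, then time, catalyst and partner cancel from one ratio, which I read from both runs' last readings, scatter included: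

selectivity factor, the logarithm of the fraction of left-handed substrate left over that of right-handed substrate left = 2.07

Fraction of left-handed substrate left = 60.5%, so fraction of right-handed substrate left = 78.4%

My reckoning gives 30.5% reacted, a product excess of 29.3% and a substrate excess of 12.9%.

The forecast gives 30%, 10% and 4.3%, so it parts from my reckoning in the two excesses, on this ground: “The likely cause is the product sequestering the catalyst, leaving an almost unselective path.”

The flask gives 23.2%, 31.7% and 10.2%.

    coupling partner + free catalyst + left-handed substrate → free catalyst + left-handed product (k = 69.0 /M²/h)
    coupling partner + free catalyst + right-handed substrate → free catalyst + right-handed product (k = 31.0 /M²/h)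
    left-handed product ⇌ right-handed product (k = 0.00140 /h)
    2 free catalyst ⇌ resting dimer (K = 5600 /M, k = 8.60 /M/h)
    free catalyst → spent catalyst (k = 0.0370 /h)

At 30 h the half-lives are 8.4 d for left-handed substrate and 19 d for right-handed substrate, both long against the time, yet the second is still twice the first. With 69% of the left-handed charge left, the factor 2.07 puts the right-handed at 83.6%; the flask holds 85%.

In the neighbour with 4.40 equiv of coupling partner, 20% of the left-handed charge is left, so the factor puts the right-handed at 46.3% and the substrate excess at 39.0%. That flask gives 49% and 41.3%.

The readings stem from a simulated flask with made-up constants; noise was put on by code.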